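The ring is numbered as follows: C1 is the quaternary carbinol carbon, C2 and C3 carry the acetates, C4=C5 is the alkene, C6 is the secondary carbinol and C7 the exocyclic CH2. The route rests on the C1–C7 disconnection. C1 lies α to C6, which can be a ketone whose other neighbour (C5) is olefinic, and O1 is cis to O2, so C1 can be the carbon of a cyclohexenone enolate held in a cis-fused 1,3-dioxolane. Its aldol reaction with monomeric formaldehyde forms C1–C7 and the quaternary stereocentre in one operation. The precursor is a 4-silyloxy-5,6-isopropylidenedioxycyclohex-2-enone, made from benzene cis-dihydrodiol by singlet-oxygen cycloaddition and asymmetric Kornblum–DeLaMare rearrangement.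

Key step: step 5

Remark: cis-cyclohexa-3,5-diene-1,2-diol (benzene cis-dihydrodiol, from microbial oxidation of benzene) is assumed to be purchasable. Atom labels C1–C7 and O1–O7 in all descriptions follow the numbering above.

Step 1
Reactants: 1 cis-cyclohexa-3,5-diene-1,2-diol
Product: 2 cis-2,2-dimethyl-3a,7a-dihydro-1,3-benzodioxole (meso diene acetonide)
Conditions: 2,2-dimethoxypropane, p-TsOH (cat.), CH2Cl2, 0 °C, short reaction time; used directly
Reagents that add atoms: 2,2-dimethoxypropane, COC(C)(C)OC
Why: Acid-catalysed transacetalisation (acetonide formation) of the cis-diol, kept cold and brief so that the dihydrodiol is not dehydrated to phenol; both stereocentres (later C1 and C2) are untouched.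

Step 2
Reactants: 2 meso diene acetonide
Product: 3 meso endoperoxide (2,3-dioxabicyclo[2.2.2]oct-5-ene with the cis-fused dioxolane anti to the O–O bridge)
Conditions: O2, tetraphenylporphyrin (cat.), visible light, CH2Cl2, −20 to 0 °C
Reagents that add atoms: oxygen, O=O
Why: Photosensitised [4+2] cycloaddition of singlet oxygen to the 1,3-diene on the face anti to the dioxolane, which places the new C3–O and C6–O bonds trans to O1/O2.

Step 3
Reactants: 3 meso endoperoxide
Product: 4 (3aR,7S,7aR)-7-hydroxy-2,2-dimethyl-3a,7a-dihydro-1,3-benzodioxol-4(7H)-one (C6 ketone, C3–OH trans to the dioxolane)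
Conditions: 9-O-acetylcupreine (6′-demethylquinine 9-acetate, 10 mol %), CH2Cl2, rt
Reagents that add atoms: none
Why: Catalytic asymmetric Kornblum–DeLaMare rearrangement, in which the chiral amine should remove one of the two enantiotopic bridgehead C–H protons with O–O cleavage, giving the ketone at that carbon (C6) and the alcohol at C3; no C–O bond is broken, so C3–OH stays trans to O2, and the desymmetrisation fixes the absolute configuration of C2 and C3.

Step 4
Reactants: 4 hydroxy enone
Product: 5 (3aR,7S,7aS)-7-(tert-butyldimethylsilyloxy)-2,2-dimethyl-3a,7a-dihydro-1,3-benzodioxol-4(7H)-one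
Conditions: TBSCl, imidazole, DMF, 0 °C to rt
Reagents that add atoms: tert-butyldimethylsilyl chloride, CC(C)(C)[Si](C)(C)Cl
Why: Standard silylation of the secondary allylic alcohol masks O3 as a base-stable, acid-labile ether for the enolate step; no stereocentre is affected.

Step 5
Reactants: 5 silyloxy enone
Product: 8 (3aR,7S,7aR)-7-(tert-butyldimethylsilyloxy)-3a-(hydroxymethyl)-2,2-dimethyl-3a,7a-dihydro-1,3-benzodioxol-4(7H)-one, via lithium enolate 6 (not isolated), via lithium aldolate 7 (not isolated)
Conditions: LDA (1.1 equiv), THF, −78 °C; CH2O (gas from cracked paraformaldehyde, N2 stream), −78 °C; AcOH/THF quench at −78 °C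
Reagents that add atoms: formaldehyde, C=O
Why: LDA removes the C1–H of 5 (C5 is olefinic and kinetic α′-deprotonation is preferred over γ-deprotonation at C3) to give the cross-conjugated lithium enolate 6, whose C1 attacks monomeric formaldehyde to form C1–C7, and protonation of aldolate 7 gives 8. The closest known reaction type is the crossed-aldol hydroxymethylation of a lithium enolate with formaldehyde, as practised on α-oxygenated carbonyl compounds that carry a fused isopropylidene acetal. No ring is closed. The new quaternary stereocentre C1 is controlled by the ring fusion: O1 is tied through the acetal carbon to O2, so formaldehyde should add to the face of C1 anti to the C2–O bond, which keeps the dioxolane cis-fused and places C7 trans to O2. The step needs C-attack and survival of the β-oxygen at C2; the dioxolane holds the C2–O bond near the nodal plane of the enolate π system, which disfavours E1cB loss at −78 °C. Because C1 is quaternary in 8, neither dehydration nor a second aldol reaction can follow.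

Step 6
Reactants: 8 hydroxymethyl ketone
Product: 9 [(3aR,7S,7aR)-7-(tert-butyldimethylsilyloxy)-2,2-dimethyl-4-oxo-7,7a-dihydro-1,3-benzodioxol-3a(4H)-yl]methyl benzoate
Conditions: BzCl, pyridine, DMAP (cat.), CH2Cl2, 0 °C
Reagents that add atoms: benzoyl chloride, O=C(Cl)c1ccccc1
Why: Nucleophile-catalysed acylation of the only free hydroxyl (primary O7) installs the benzoate; the quaternary C1 excludes dehydration or epimerisation of the β-hydroxy ketone.

Step 7
Reactants: 9 benzoate
Product: 10 [(1R,2R,3S)-1,2,3-trihydroxy-6-oxocyclohex-4-en-1-yl]methyl benzoate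
Conditions: TFA–H2O (9:1), 0 °C to rt
Reagents that add atoms: none
Why: Acid hydrolysis of the isopropylidene acetal and of the allylic TBS ether in one operation; no C–O bond at C1–C3 is broken, and the quaternary C1 blocks dehydrative aromatisation.

Step 8
Reactants: 10 triol enone
Product: 11 [(1R,2R,3S)-2,3-diacetoxy-1-hydroxy-6-oxocyclohex-4-en-1-yl]methyl benzoate
Conditions: Ac2O, pyridine, DMAP (cat.), CH2Cl2, 0 °C
Reagents that add atoms: acetic anhydride, CC(=O)OC(C)=O
Why: Acetylation should take the two secondary hydroxyls (O2, O3) and leave the hindered tertiary α-ketol hydroxyl at C1 free under these mild conditions.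

Step 9
Reactants: 11 diacetate enone
Product: 12 [(1S,2R,3S,6S)-2,3-diacetoxy-1,6-dihydroxycyclohex-4-en-1-yl]methyl benzoate (target)
Conditions: NaBH4, CeCl3·7H2O, MeOH, −78 °C; AcOH quench at −78 °C
Reagents that add atoms: none
Why: Luche 1,2-reduction; in the preferred half-chair of 11 (both acetates and C7 pseudo-equatorial, C1–OH axial) hydride should add axially to C6 anti to the axial C1–O bond, so the new C6–OH is pseudo-equatorial and cis to C1–OH.

Compound list
1 | cis-cyclohexa-3,5-diene-1,2-diol (meso) | O[C@@H]1C=CC=C[C@@H]1O | starting material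
2 | cis-2,2-dimethyl-3a,7a-dihydro-1,3-benzodioxole (meso) | CC1(C)O[C@@H]2C=CC=C[C@@H]2O1 | intermediate
3 | meso endoperoxide, 4,4-dimethyl-3,5,10,11-tetraoxatricyclo[5.2.2.0(2,6)]undec-8-ene, peroxide bridge anti to the dioxolane | O1[C@H]2C=C[C@@H](O1)[C@@H]3OC(C)(C)O[C@H]23 | intermediate
4 | (3aR,7S,7aR)-7-hydroxy-2,2-dimethyl-3a,7a-dihydro-1,3-benzodioxol-4(7H)-one | O[C@H]1C=CC(=O)[C@@H]2OC(C)(C)O[C@H]12 | intermediate
5 | (3aR,7S,7aS)-7-(tert-butyldimethylsilyloxy)-2,2-dimethyl-3a,7a-dihydro-1,3-benzodioxol-4(7H)-one | CC(C)(C)[Si](C)(C)O[C@H]1C=CC(=O)[C@@H]2OC(C)(C)O[C@H]12 | intermediate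
6 | lithium enolate of 5 (C6–OLi, C6=C1; C2 and C3 unchanged) | CC(C)(C)[Si](C)(C)O[C@H]1C=CC(O[Li])=C2OC(C)(C)O[C@H]12 | intermediate
7 | lithium aldolate (lithium alkoxide of 8 at O7) | CC(C)(C)[Si](C)(C)O[C@H]1C=CC(=O)[C@]2(CO[Li])OC(C)(C)O[C@H]12 | intermediate
8 | (3aR,7S,7aR)-7-(tert-butyldimethylsilyloxy)-3a-(hydroxymethyl)-2,2-dimethyl-3a,7a-dihydro-1,3-benzodioxol-4(7H)-one | CC(C)(C)[Si](C)(C)O[C@H]1C=CC(=O)[C@]2(CO)OC(C)(C)O[C@H]12 | intermediate
9 | [(3aR,7S,7aR)-7-(tert-butyldimethylsilyloxy)-2,2-dimethyl-4-oxo-7,7a-dihydro-1,3-benzodioxol-3a(4H)-yl]methyl benzoate | CC(C)(C)[Si](C)(C)O[C@H]1C=CC(=O)[C@]2(COC(=O)c3ccccc3)OC(C)(C)O[C@H]12 | intermediate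
10 | [(1R,2R,3S)-1,2,3-trihydroxy-6-oxocyclohex-4-en-1-yl]methyl benzoate | O[C@H]1C=CC(=O)[C@@](O)(COC(=O)c2ccccc2)[C@@H]1O | intermediate
11 | [(1R,2R,3S)-2,3-diacetoxy-1-hydroxy-6-oxocyclohex-4-en-1-yl]methyl benzoate | CC(=O)O[C@H]1C=CC(=O)[C@@](O)(COC(=O)c2ccccc2)[C@@H]1OC(C)=O | intermediate
12 | [(1S,2R,3S,6S)-2,3-diacetoxy-1,6-dihydroxycyclohex-4-en-1-yl]methyl benzoate | CC(=O)O[C@H]1C=C[C@H](O)[C@@](O)(COC(=O)c2ccccc2)[C@@H]1OC(C)=O | target

Total step count: 9
Longest linear sequence: 9 steps (1 to 12)

Steps most likely to fail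

Step 5 (key step). The enolate may lose the C2 oxygen by β-elimination and aromatise, or the aldol may revert before the quench. The fallback avoids a basic enolate and sets out from 5. Soft enolisation (TMSOTf, Et3N, CH2Cl2, 0 °C) should give the trimethylsilyl dienol ether F1. A lanthanide-triflate-catalysed aqueous Mukaiyama aldol of F1 (aq. HCHO, Yb(OTf)3 cat., THF, rt), under the same ring-fusion control, comes back to the route at 8.

Step 3. Discrimination between the two enantiotopic bridgehead protons may be poor, or a non-selective background rearrangement may compete, giving 4 of low enantiomeric purity; the sense of induction also has to be confirmed on the first run, with the quinidine-derived pseudoenantiomeric catalyst used if it is opposite. The fallback replaces the chiral base by an enzymatic desymmetrisation and sets out from 3: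
- Thiourea (MeOH, rt) reduces the O–O bond to the meso diol F2.
- A lipase chosen by screening to acylate the C6 hydroxyl (vinyl acetate, organic solvent) gives the monoacetate F3.
- TBSCl/imidazole silylates the remaining C3 hydroxyl to the silyl ether acetate F4.
- K2CO3/MeOH removes the acetate to the alcohol F5.
- Dess–Martin oxidation of the C6 hydroxyl comes back to the route at 5.

Step 9. Hydride may add to C6 with poor facial selectivity (attack syn to C1–OH from a chelated or ring-flipped conformer), or an acyl group may migrate to the new alkoxide. The fallback moves the reduction to a stage where a hydroxyl can deliver the hydride and sets out from 8: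
- Me4NBH(OAc)3 (MeCN–AcOH, −30 °C, Saksena–Evans reduction) is bound by the free C7–OH and delivers hydride to C6 from the C7 face, giving the diol F6 with C6–OH cis to O1.
- BzCl/2,4,6-collidine (CH2Cl2, −40 °C) benzoylates only the primary hydroxyl to the benzoate F7.
- Levulinic acid, DIC and DMAP mask C6–OH as the levulinate F8.
- TFA–H2O removes acetonide and TBS ether to the triol F9.
- Ac2O/pyridine gives the diacetate F10.
- Hydrazine acetate (pyridine–AcOH, rt) removes only the levulinate and comes back to the route at 12.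

Further compounds
F1 | step 5 | trimethylsilyl dienol ether of 5 (C6–OSiMe3, C6=C1) | CC(C)(C)[Si](C)(C)O[C@H]1C=CC(O[Si](C)(C)C)=C2OC(C)(C)O[C@H]12
F2 | step 3 | meso 2,2-dimethyl-3a,4,7,7a-tetrahydro-1,3-benzodioxole-4,7-diol, both hydroxyls anti to the dioxolane | O[C@H]1C=C[C@@H](O)[C@@H]2OC(C)(C)O[C@H]12
F3 | step 3 | monoacetate of F2, acetate on O6, free hydroxyl at C3 | O[C@H]1C=C[C@@H](OC(C)=O)[C@@H]2OC(C)(C)O[C@H]12
F4 | step 3 | C3 tert-butyldimethylsilyl ether of F3 (O6 acetate) | CC(C)(C)[Si](C)(C)O[C@H]1C=C[C@@H](OC(C)=O)[C@@H]2OC(C)(C)O[C@H]12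
F5 | step 3 | C3 silyl ether with free C6 hydroxyl (anti to the dioxolane) | CC(C)(C)[Si](C)(C)O[C@H]1C=C[C@@H](O)[C@@H]2OC(C)(C)O[C@H]12
F6 | step 9 | 1,3-diol from 8: C6–OH cis to O1, free C7–OH, acetonide and C3 silyl ether retained | CC(C)(C)[Si](C)(C)O[C@H]1C=C[C@H](O)[C@]2(CO)OC(C)(C)O[C@H]12
F7 | step 9 | O7 benzoate of F6 with free C6–OH | CC(C)(C)[Si](C)(C)O[C@H]1C=C[C@H](O)[C@]2(COC(=O)c3ccccc3)OC(C)(C)O[C@H]12
F8 | step 9 | O6 levulinate of F7 | CC(C)(C)[Si](C)(C)O[C@H]1C=C[C@H](OC(=O)CCC(C)=O)[C@]2(COC(=O)c3ccccc3)OC(C)(C)O[C@H]12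
F9 | step 9 | 1,2,3-triol with O6 levulinate and O7 benzoate | O[C@H]1C=C[C@H](OC(=O)CCC(C)=O)[C@@](O)(COC(=O)c2ccccc2)[C@@H]1O
F10 | step 9 | 2,3-diacetate of F9 (O6 levulinate of the target) | CC(=O)O[C@H]1C=C[C@H](OC(=O)CCC(C)=O)[C@@](O)(COC(=O)c2ccccc2)[C@@H]1OC(C)=O
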